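**Plan**

- Retrosynthesis: the benzil is read as the open form of a 2-aryl-2-hydroxybenzofuran-3(2H)-one, so the O7–C(outer carbonyl) bond is re-formed on paper. Then the anisyl–C(outer carbonyl) bond is cut (α-arylation), then the bond between the two carbonyl carbons (Dieckmann), the O7–CH2 bond (Williamson), and the pyran bonds C4–C4a and O1–C2 (propargyl ether Claisen cascade).
- Enabling feature: on ring A (chromene numbering: C5–OMe, C6–acyl, C7–OH) the C7 hydroxyl is ortho to the diketone. O7 and the anisyl-bearing carbonyl carbon can therefore be joined in a five-membered benzofuran-3(2H)-one ring, which makes that carbon an acidic, arylatable C2–H.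
- Forward order: ring A comes intact from methyl 2,4,6-trihydroxybenzoate. The pyran is closed first, on the monocyclic salicylate, where the hydrogen-bonded hydroxyl (future C5–O) steers the sigmatropic shift. The furanone follows, then the anisyl group is joined, then oxidation at the same carbon opens the tether.
- Stereochemistry: the target has no stereocenter. The C2 center of 13 forms racemic and is erased in the last step.

Key step: step 7

Remark (assumption): hemiketal 15 and benzil 16 are ring–chain tautomers of one compound; the open, hydrogen-bonded form drawn for the target is taken as the form obtained after acidic work-up.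

Remark (numbering): benzoate numbering is used for 1–6, chromene numbering for 7, 8 and 16, and furo[3,2-g]chromene numbering (O1, C2, C3, C3a, C4, C4a, C5, C6, C7, O8, C8a, C9, C9a) for 9–15.

**Route**

Step 1
Reactants: 1 methyl 2,4,6-trihydroxybenzoate; 2 3-chloro-3-methylbut-1-yne
Product: 3 methyl 2,6-dihydroxy-4-[(2-methylbut-3-yn-2-yl)oxy]benzoate
Conditions: CuCl2·2H2O (1 mol%), DBU (1.1 equiv), MeCN, 0 °C
Reagents that add atoms: none
Why: Copper-catalyzed O-propargylation of a phenol with a tertiary propargylic chloride (via a copper allenylidene): one equivalent of DBU ionizes the 4-OH, which is para to the ester and the only hydroxyl not hydrogen-bonded to it, so the ether should form there and leave the two ortho hydroxyls free.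

Step 2
Reactants: 3 methyl 2,6-dihydroxy-4-[(2-methylbut-3-yn-2-yl)oxy]benzoate; 4 methyl bromoacetate
Product: 5 methyl 2-hydroxy-6-(2-methoxy-2-oxoethoxy)-4-[(2-methylbut-3-yn-2-yl)oxy]benzoate
Conditions: K2CO3 (1.1 equiv), 4 (1.05 equiv), acetone, 56 °C
Reagents that add atoms: none
Why: Williamson ether synthesis on one of two equivalent hydroxyls; once the first is alkylated, the last hydroxyl is fixed in a hydrogen bond to the ester carbonyl and should resist a second alkylation, and 56 °C is far below the temperature at which the propargyl ether rearranges.

Step 3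
Reactants: 5 methyl 2-hydroxy-6-(2-methoxy-2-oxoethoxy)-4-[(2-methylbut-3-yn-2-yl)oxy]benzoate
Product: 7 methyl 5-hydroxy-7-(2-methoxy-2-oxoethoxy)-2,2-dimethyl-2H-chromene-6-carboxylate, via ortho-allenyl phenol 6 (not isolated)
Conditions: xylene, 140 °C, argon
Reagents that add atoms: none
Why: Aromatic propargyl Claisen rearrangement, then 1,5-hydrogen shift and oxa-6π electrocyclization: the hydrogen-bonded salicylate chelate gives the ring bond between C3 and C4 the greater double-bond character, so the [3,3] shift should go to C3 beside the free hydroxyl and not to C5 beside the glycolate ether, as is known for 2-hydroxy-4-propargyloxy aryl ketones and esters, and the pyran then closes with the former ether oxygen while the chelated hydroxyl stays out.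

Step 4
Reactants: 7 methyl 5-hydroxy-7-(2-methoxy-2-oxoethoxy)-2,2-dimethyl-2H-chromene-6-carboxylate
Product: 8 methyl 5-methoxy-7-(2-methoxy-2-oxoethoxy)-2,2-dimethyl-2H-chromene-6-carboxylate
Conditions: MeI (2 equiv), K2CO3 (1.5 equiv), DMF, 40 °C
Reagents that add atoms: iodomethane, CI
Why: Williamson O-methylation of a hindered, hydrogen-bonded phenol, which needs a dipolar solvent and gentle warming but should leave both esters and the chromene double bond untouched.

Step 5
Reactants: 8 methyl 5-methoxy-7-(2-methoxy-2-oxoethoxy)-2,2-dimethyl-2H-chromene-6-carboxylate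
Product: 9 methyl 3-hydroxy-4-methoxy-7,7-dimethyl-7H-furo[3,2-g]chromene-2-carboxylate
Conditions: KOtBu (1.5 equiv), THF, 0 °C to rt; then 1 M HCl
Reagents that add atoms: none
Why: Dieckmann condensation: the enolate of the aryloxyacetate attacks the neighboring aryl ester (5-exo-trig), methoxide leaves, and deprotonation of the product, a β-keto ester that rests as the aromatic 3-hydroxybenzofuran, pulls the equilibrium over; this makes the bond between the two future carbonyl carbons of the benzil.

Step 6
Reactants: 9 methyl 3-hydroxy-4-methoxy-7,7-dimethyl-7H-furo[3,2-g]chromene-2-carboxylate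
Product: 11 4-methoxy-7,7-dimethyl-7H-furo[3,2-g]chromen-3(2H)-one, via β-keto acid 10 (not isolated)
Conditions: NaOH (2 M aq.), MeOH, 65 °C, argon; then HCl to pH 2, 45 °C
Reagents that add atoms: none
Why: Ester saponification followed by decarboxylation of the β-keto acid on acidification, the classical passage from a 3-hydroxybenzofuran-2-carboxylate to the benzofuran-3(2H)-one; the acid stage is kept dilute and mild so that the chromene double bond is not protonated.

Step 7
Reactants: 11 4-methoxy-7,7-dimethyl-7H-furo[3,2-g]chromen-3(2H)-one; 12 4-bromoanisole
Product: 13 racemic 4-methoxy-2-(4-methoxyphenyl)-7,7-dimethyl-7H-furo[3,2-g]chromen-3(2H)-one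
Conditions: Pd(OAc)2 (3 mol%), XPhos (2-dicyclohexylphosphino-2′,4′,6′-triisopropylbiphenyl, 6 mol%), NaOtBu (2.2 equiv), 12 (0.95 equiv), THF/toluene, 65 °C, argon; then degassed AcOH
Reagents that add atoms: none
Why: NaOtBu converts 11 fully into the sodium 3-benzofuranolate, zerovalent palladium (formed from Pd(OAc)2 and XPhos) adds oxidatively to the C–Br bond of 12, the enolate replaces bromide on divalent palladium, and C–C reductive elimination from the carbon-bound enolate joins C2 to the anisyl ring. This is the palladium-catalyzed α-arylation of ketone enolates with aryl bromides, used here on a benzofuran-3(2H)-one. No ring is closed; the furanone ring is already present and only holds O7 on the carbon being arylated, which makes C2 the sole acidic site because the other α-position, C3a, is an aromatic carbon. The new C2 stereocenter forms racemic under no control and is of no consequence, since it is enolizable and is erased in step 8. The step needs carbon- over oxygen-arylation and mono- over diarylation: the bulky biaryl phosphine favors reductive elimination from the carbon-bound palladium enolate, and the product enolate is more stabilized and more hindered, so a second coupling to a quaternary center should be slow with 12 as the limiting reagent. Full enolization before heating also keeps neutral ketone away from its own enolate, which suppresses aldol self-condensation, and the reaction and work-up are run under argon because the product enol is air-sensitive.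

Step 8
Reactants: 13 racemic 4-methoxy-2-(4-methoxyphenyl)-7,7-dimethyl-7H-furo[3,2-g]chromen-3(2H)-one
Product: 16 1-(7-hydroxy-5-methoxy-2,2-dimethyl-2H-chromen-6-yl)-2-(4-methoxyphenyl)ethane-1,2-dione, via 2-hydroperoxy furanone 14 (not isolated), via 2-hydroxy hemiketal 15 (not isolated)
Conditions: O2 (1 atm), Cs2CO3 (0.3 equiv), P(OEt)3 (1.5 equiv), DMSO, 20 °C; then aq. NH4Cl
Reagents that add atoms: dioxygen, O=O
Why: Base-mediated autoxidation of an enolate (α-hydroxylation of a ketone with O2 and a phosphite reductant): the very acidic C2–H gives the enolate, O2 adds at C2, P(OEt)3 reduces the hydroperoxide to the hemiketal, and ring–chain tautomerism then frees O7 as the hydrogen-bonded phenol and turns C2 into the second carbonyl, which also removes the only stereocenter.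

**Compound list**

1 | methyl 2,4,6-trihydroxybenzoate | COC(=O)c1c(O)cc(O)cc1O | starting material
2 | 3-chloro-3-methylbut-1-yne | C#CC(C)(C)Cl | starting material
3 | methyl 2,6-dihydroxy-4-[(2-methylbut-3-yn-2-yl)oxy]benzoate | COC(=O)c1c(O)cc(OC(C)(C)C#C)cc1O | intermediate
4 | methyl bromoacetate | COC(=O)CBr | starting material
5 | methyl 2-hydroxy-6-(2-methoxy-2-oxoethoxy)-4-[(2-methylbut-3-yn-2-yl)oxy]benzoate | COC(=O)COc1cc(OC(C)(C)C#C)cc(O)c1C(=O)OC | intermediate
6 | methyl 2,4-dihydroxy-6-(2-methoxy-2-oxoethoxy)-3-(3-methylbuta-1,2-dien-1-yl)benzoate | COC(=O)COc1cc(O)c(C=C=C(C)C)c(O)c1C(=O)OC | intermediate (not isolated)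
7 | methyl 5-hydroxy-7-(2-methoxy-2-oxoethoxy)-2,2-dimethyl-2H-chromene-6-carboxylate | COC(=O)COc1cc2OC(C)(C)C=Cc2c(O)c1C(=O)OC | intermediate
8 | methyl 5-methoxy-7-(2-methoxy-2-oxoethoxy)-2,2-dimethyl-2H-chromene-6-carboxylate | COC(=O)COc1cc2OC(C)(C)C=Cc2c(OC)c1C(=O)OC | intermediate
9 | methyl 3-hydroxy-4-methoxy-7,7-dimethyl-7H-furo[3,2-g]chromene-2-carboxylate | COC(=O)c1oc2cc3OC(C)(C)C=Cc3c(OC)c2c1O | intermediate
10 | 3-hydroxy-4-methoxy-7,7-dimethyl-7H-furo[3,2-g]chromene-2-carboxylic acid | OC(=O)c1oc2cc3OC(C)(C)C=Cc3c(OC)c2c1O | intermediate (not isolated)
11 | 4-methoxy-7,7-dimethyl-7H-furo[3,2-g]chromen-3(2H)-one | O=C1COc2cc3OC(C)(C)C=Cc3c(OC)c12 | intermediate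
12 | 4-bromoanisole | COc1ccc(Br)cc1 | starting material
13 | racemic 4-methoxy-2-(4-methoxyphenyl)-7,7-dimethyl-7H-furo[3,2-g]chromen-3(2H)-one | COc1ccc(C2Oc3cc4OC(C)(C)C=Cc4c(OC)c3C2=O)cc1 | intermediate
14 | racemic 2-hydroperoxy-4-methoxy-2-(4-methoxyphenyl)-7,7-dimethyl-7H-furo[3,2-g]chromen-3(2H)-one | COc1ccc(C2(OO)Oc3cc4OC(C)(C)C=Cc4c(OC)c3C2=O)cc1 | intermediate (not isolated)
15 | racemic 2-hydroxy-4-methoxy-2-(4-methoxyphenyl)-7,7-dimethyl-7H-furo[3,2-g]chromen-3(2H)-one | COc1ccc(C2(O)Oc3cc4OC(C)(C)C=Cc4c(OC)c3C2=O)cc1 | intermediate (not isolated)
16 | 1-(7-hydroxy-5-methoxy-2,2-dimethyl-2H-chromen-6-yl)-2-(4-methoxyphenyl)ethane-1,2-dione | COc1ccc(C(=O)C(=O)c2c(O)cc3c(c2OC)C=CC(C)(C)O3)cc1 | target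

**Step count and risks**

Total step count: 8. Longest linear sequence: 8 steps (1 to 16); 2, 4 and 12 are bought.

Steps most likely to fail, most uncertain first:

Step 7. The strongly stabilized benzofuranolate may couple through oxygen instead of carbon, may be arylated twice, or may bind palladium so firmly that turnover stalls. The fallback sets out from 11 and comes back at 13. The potassium enolate of 11 (KOtBu, THF/tBuOH, 0 °C to rt) would be treated with bis(4-methoxyphenyl)iodonium tetrafluoroborate. This is a transition-metal-free arylation of a stabilized enolate by ligand coupling on trivalent iodine; it transfers one anisyl group to C2 and needs no catalyst that the enolate could poison. No new compound lies on this way.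

Step 3. Regiocontrol of the sigmatropic shift may be lost: at 140 °C the hydrogen bond that fixes the ring bonds is weakened, and migration to the carbon beside the glycolate ether would lead to the angular ring fusion. The fallback sets out from 3 and comes back at 7. Diol 3 itself would be heated (xylene, 140 °C); its two ortho positions are equivalent by symmetry, so only one chromene can arise, methyl 5,7-dihydroxy-2,2-dimethyl-2H-chromene-6-carboxylate F1. F1 would then be alkylated with one equivalent of 4 (K2CO3, acetone, 56 °C). The 7-hydroxyl, flanked only by C8–H, should react in preference to the 5-hydroxyl wedged between the ester and the C4 vinyl carbon, giving 7. Regiochemistry then rests on the site selectivity of an O-alkylation and no longer on the course of the rearrangement.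

Step 8. Over-oxidation may occur: the α-hydroperoxide may fragment, or peroxide anion may attack the newly formed 1,2-diketone, and either process cleaves the bond between the two carbonyl carbons. The fallback sets out from 13 and comes back at 15, which opens to 16. The sodium enolate of 13 (NaHMDS, THF, −78 °C) would be hydroxylated with 2-(phenylsulfonyl)-3-phenyloxaziridine. This is a direct electrophilic oxygen transfer (Davis oxidation) in which no peroxide is ever present. No new compound lies on this way.

**Further compounds**

F0 | step 7 | none | none
F1 | step 3 | methyl 5,7-dihydroxy-2,2-dimethyl-2H-chromene-6-carboxylate | COC(=O)c1c(O)cc2OC(C)(C)C=Cc2c1O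
F0 | step 8 | none | none
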